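The small charge in this flask was X: its solution could hold at most 190 mM against 1.9 M of Z, and at the start it held none.

| flask | Z | X | remark | time |
|---|---|---|---|---|
| delta | 1.9 M | 190 mM (held) | the very flask that is asked about, followed so far |  |
| flask | 1.9 M | 190 mM (held) |  | 15 min |

delta run (percent of the Z charged)

| time / min | J / % |
|---|---|
| 0.500 | 3.3 |
| 0.833 | 8.5 |
| 1.33 | 15.5 |
| 2.00 | 18.3 |
| 3.00 | 17.6 |
| 5.00 | 13.7 |

(scatter of a reading: 0.5 percentage points)

- the earlier runs were read with a standard deviation of 0.5 percentage points
- at the start none of X is in solution

1. the best time, 15 min at the latest, for J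
2. the amount of J, in percent of the Z charged, at that time

I first asked which given numbers had to be known well. The limit 15 min mattered little to my reckoning, since J had already fallen from 18.3% at 2.00 min to 13.7% at 5.00 min. The charges did not enter the reading of the peak, since the delta run is this same flask. The readings at 1.33 min, 2.00 min and 3.00 min did matter: an error of 0.5 percentage points at 2.00 min passes almost directly into the height. So I committed to a peak between 2.00 min and 3.00 min, a little above 18.3%.

The charges served the balance of X. I defined the filling share f as the part of the Z that one saturated solution serves with one exchange each, f = 10.0%. J carries two exchanges, so the reading at 2.00 min asked for at least 3.66 fillings: in this flask, X had to keep crossing from the gas.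

The forecast gave 18.7% at 2.35 min, holding that “the early maximum is the best point”.

The flask gave 18.9% at 2.28 min.

    Z + D ⇌ Q + E (K = 33.0, k = 0.170 /M/s)
    E + D ⇌ Q + J (K = 12.0, k = 0.150 /M/s)
    J + D ⇌ Q + G (K = 100, k = 0.100 /M/s)
    X ⇌ D, rate k4*(csat - [D]) (kL = 0.190 /s)

At 2.28 min, the leaving ligand Q, one per exchange, stood at 2.32 M in this flask. That is 12.2 fillings, against the 3.78 that J itself required; the other exchanges stood in E and G.

In the neighbour flask with 0.47 M of Z, f is 40.4%, so one filling serves 20.2% of that Z as J. Its computed best of 30.2% required at least 1.50 fillings, and Z, the limiting reagent there, had 0.79% left at the end.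

The earlier runs and the new flask are calculated with made-up constants; noise was put on by code.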